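**Retrosynthetic overview**
1. Target 19 ⇐ Mitsunobu esterification of acid 13 with hydroxytyrosol 18 (18 from catechol and glyoxylic acid).
2. Dihydropyran ester 11 ⇐ acyl-lactone (Korte) rearrangement of the α-formyl derivative of δ-lactone 9.
3. δ-Lactone 9 ⇐ one-carbon ring expansion of γ-lactone 6 by a Wolff 1,2-shift with internal ketene capture (key step).
4. γ-Lactone 6 ⇐ conjugate addition/enolate alkylation on (5S)-5-methylfuran-2(5H)-one 1, which sets all three stereocentres.
5. Ring order: γ-lactone (bought) → δ-lactone → 3,4-dihydro-2H-pyran; the arene is carried in from catechol.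

Assumption: 1 is bought as the single (S) enantiomer, and the tert-butyl group of 3 is a carboxyl protecting group.

Step 1
Reactants: 1 (5S)-5-methylfuran-2(5H)-one; 2 1,3-dithiane; 3 tert-butyl 2-bromoacetate
Product: 6 tert-butyl 2-[(3R,4R,5S)-4-(1,3-dithian-2-yl)-5-methyl-2-oxooxolan-3-yl]acetate, via 2-lithio-1,3-dithiane 4 (not isolated), via lithium lactone enolate 5 (not isolated)
Conditions: 2, n-BuLi, THF, −30 °C; 1, THF–DMPU, −78 °C; then 3, −78 to −20 °C
Reagents that add atoms: none
Why: Michael addition of the sulfur-stabilised formyl-anion equivalent occurs anti to the C5 methyl group and the lactone enolate is then alkylated anti to the new C4 substituent (conjugate addition/enolate alkylation), giving the trans,trans triad from the single stereocentre of 1.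

Step 2
Reactants: 6 tert-butyl 2-[(3R,4R,5S)-4-(1,3-dithian-2-yl)-5-methyl-2-oxooxolan-3-yl]acetate
Product: 9 tert-butyl 2-[(4R,5R,6S)-5-(1,3-dithian-2-yl)-6-methyl-2-oxooxan-4-yl]acetate, via hydroxy diazoketone 7 (not isolated), via ketene 8 (not isolated)
Conditions: Me3SiCHN2, n-BuLi, THF, −78 °C; AcOH, MeOH, 0 °C; evaporate; CH2Cl2, hν (390 nm LED), 20 °C
Reagents that add atoms: (trimethylsilyl)diazomethane, C[Si](C)(C)C=[N+]=[N-]
Why: Proposed new method: lithio(trimethylsilyl)diazomethane should open the lactone carbonyl in preference to the hindered tert-butyl ester, protodesilylation gives the γ-hydroxy α-diazoketone, and photochemical Wolff rearrangement migrates the ring carbon with retention of configuration to a ketene that the freed C–OH captures in a 6-membered closure, so the γ-lactone becomes the homologous δ-lactone in one flask; the closest known reaction types are the Arndt–Eistert homologation (Wolff rearrangement of diazoketones made from acid chlorides), ring-opening of lactones by lithiated diazo esters, and alcohol capture of Wolff ketenes.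

Step 3
Reactants: 9 tert-butyl 2-[(4R,5R,6S)-5-(1,3-dithian-2-yl)-6-methyl-2-oxooxan-4-yl]acetate
Product: 11 methyl (2S,3R,4R)-4-(2-tert-butoxy-2-oxoethyl)-3-(1,3-dithian-2-yl)-2-methyl-3,4-dihydro-2H-pyran-5-carboxylate, via sodium formyl-lactone enolate 10 (not isolated)
Conditions: NaH, HCO2Me, THF, 0 to 20 °C; AcOH; MeOH, TsOH (cat.), 45 °C
Reagents that add atoms: methyl formate, COC=O; methanol, CO
Why: Claisen formylation at the more acidic lactone α-CH2 is followed by the acyl-lactone (Korte) rearrangement, in which methanolysis of the activated lactone gives the methyl ester and the freed ring oxygen closes on the formyl carbon with loss of water to the vinylogous carbonate; the C2–O bond is never broken, so no stereocentre changes.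

Step 4
Reactants: 11 methyl (2S,3R,4R)-4-(2-tert-butoxy-2-oxoethyl)-3-(1,3-dithian-2-yl)-2-methyl-3,4-dihydro-2H-pyran-5-carboxylate
Product: 13 2-[(2S,3R,4R)-3-formyl-5-(methoxycarbonyl)-2-methyl-3,4-dihydro-2H-pyran-4-yl]acetic acid, via aldehyde tert-butyl ester 12 (not isolated)
Conditions: PhI(OCOCF3)2, MeCN–H2O 9:1, 0 °C; evaporate; TFA–CH2Cl2 1:2, 0 to 20 °C
Reagents that add atoms: water, O
Why: Iodine(III)-mediated oxidative hydrolysis of the dithioacetal frees the aldehyde and acidolysis of the tert-butyl ester (loss of isobutene) frees the acid, while the push-pull enol ether is inert and the aldehyde α-centre already has the all-trans, thermodynamically preferred configuration.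

Step 5
Reactants: 14 catechol; 15 glyoxylic acid
Product: 16 2-(3,4-dihydroxyphenyl)-2-hydroxyacetic acid (racemic)
Conditions: NaOH, H2O, 20 °C; then HCl
Reagents that add atoms: none
Why: Base-mediated electrophilic hydroxyalkylation of the catecholate by glyoxylate occurs para to a phenoxide oxygen (Friedel–Crafts-type aromatic substitution), and the new stereocentre is removed in the next step.

Step 6
Reactants: 16 2-(3,4-dihydroxyphenyl)-2-hydroxyacetic acid
Product: 17 2-(3,4-dihydroxyphenyl)acetic acid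
Conditions: H2 (4 bar), Pd/C, AcOH, cat. H2SO4, 70 °C
Reagents that add atoms: none
Why: Acid-assisted catalytic hydrogenolysis cleaves the electron-rich benzylic C–OH bond and leaves the arene and the acid untouched.

Step 7
Reactants: 17 2-(3,4-dihydroxyphenyl)acetic acid
Product: 18 4-(2-hydroxyethyl)benzene-1,2-diol (hydroxytyrosol)
Conditions: LiAlH4, THF, reflux; aq. HCl work-up
Reagents that add atoms: none
Why: Hydride reduction of the carboxylic acid gives the primary alcohol; the phenols are only deprotonated and return on work-up.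

Step 8
Reactants: 13 2-[(2S,3R,4R)-3-formyl-5-(methoxycarbonyl)-2-methyl-3,4-dihydro-2H-pyran-4-yl]acetic acid; 18 4-(2-hydroxyethyl)benzene-1,2-diol
Product: 19 methyl (2S,3R,4R)-4-{2-[2-(3,4-dihydroxyphenyl)ethoxy]-2-oxoethyl}-3-formyl-2-methyl-3,4-dihydro-2H-pyran-5-carboxylate
Conditions: PPh3, DIAD, THF, 0 to 20 °C
Reagents that add atoms: none
Why: Mitsunobu esterification is chemoselective because only the primary alcohol is activated as the oxyphosphonium ion and only the carboxylic acid is acidic enough to act as the nucleophile, so the free catechol needs no protection and no stereocentre is touched.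

**Compound list**
1 | (5S)-5-methylfuran-2(5H)-one | O=C1O[C@@H](C)C=C1 | starting material
2 | 1,3-dithiane | C1CSCSC1 | starting material
3 | tert-butyl 2-bromoacetate | CC(C)(C)OC(=O)CBr | starting material
4 | 2-lithio-1,3-dithiane | [Li]C1SCCCS1 | intermediate
5 | lithium (4R,5S)-4-(1,3-dithian-2-yl)-5-methyl-4,5-dihydrofuran-2-olate | [Li]OC1=C[C@@H](C2SCCCS2)[C@H](C)O1 | intermediate
6 | tert-butyl 2-[(3R,4R,5S)-4-(1,3-dithian-2-yl)-5-methyl-2-oxooxolan-3-yl]acetate | O=C1O[C@@H](C)[C@H](C2SCCCS2)[C@H]1CC(=O)OC(C)(C)C | intermediate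
7 | tert-butyl (3R,4R,5S)-3-(2-diazoacetyl)-4-(1,3-dithian-2-yl)-5-hydroxyhexanoate | O[C@@H](C)[C@H](C1SCCCS1)[C@H](C(=O)C=[N+]=[N-])CC(=O)OC(C)(C)C | intermediate
8 | tert-butyl (3S,4R,5S)-4-(1,3-dithian-2-yl)-5-hydroxy-3-(2-oxoethenyl)hexanoate | O[C@@H](C)[C@H](C1SCCCS1)[C@H](C=C=O)CC(=O)OC(C)(C)C | intermediate
9 | tert-butyl 2-[(4R,5R,6S)-5-(1,3-dithian-2-yl)-6-methyl-2-oxooxan-4-yl]acetate | O=C1O[C@@H](C)[C@H](C2SCCCS2)[C@H](C1)CC(=O)OC(C)(C)C | intermediate
10 | sodium [(4R,5R,6S)-4-(2-tert-butoxy-2-oxoethyl)-5-(1,3-dithian-2-yl)-6-methyl-2-oxooxan-3-ylidene]methanolate | O=C1O[C@@H](C)[C@H](C2SCCCS2)[C@H](C1=C[O-])CC(=O)OC(C)(C)C.[Na+] | intermediate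
11 | methyl (2S,3R,4R)-4-(2-tert-butoxy-2-oxoethyl)-3-(1,3-dithian-2-yl)-2-methyl-3,4-dihydro-2H-pyran-5-carboxylate | COC(=O)C1=CO[C@@H](C)[C@H](C2SCCCS2)[C@H]1CC(=O)OC(C)(C)C | intermediate
12 | methyl (2S,3R,4R)-4-(2-tert-butoxy-2-oxoethyl)-3-formyl-2-methyl-3,4-dihydro-2H-pyran-5-carboxylate | COC(=O)C1=CO[C@@H](C)[C@H](C=O)[C@H]1CC(=O)OC(C)(C)C | intermediate
13 | 2-[(2S,3R,4R)-3-formyl-5-(methoxycarbonyl)-2-methyl-3,4-dihydro-2H-pyran-4-yl]acetic acid | COC(=O)C1=CO[C@@H](C)[C@H](C=O)[C@H]1CC(=O)O | intermediate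
14 | catechol (benzene-1,2-diol) | Oc1ccccc1O | starting material
15 | glyoxylic acid | O=CC(=O)O | starting material
16 | 2-(3,4-dihydroxyphenyl)-2-hydroxyacetic acid (racemic) | OC(C(=O)O)c1ccc(O)c(O)c1 | intermediate
17 | 2-(3,4-dihydroxyphenyl)acetic acid | OC(=O)Cc1ccc(O)c(O)c1 | intermediate
18 | 4-(2-hydroxyethyl)benzene-1,2-diol (hydroxytyrosol) | OCCc1ccc(O)c(O)c1 | intermediate
19 | methyl (2S,3R,4R)-4-{2-[2-(3,4-dihydroxyphenyl)ethoxy]-2-oxoethyl}-3-formyl-2-methyl-3,4-dihydro-2H-pyran-5-carboxylate | COC(=O)C1=CO[C@@H](C)[C@H](C=O)[C@H]1CC(=O)OCCc1ccc(O)c(O)c1 | target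

**Step count:** 8 steps in total (steps 2, 3 and 4 are each run as a telescoped two-stage operation). The longest linear sequence is 5 steps (1, 2, 3, 4, 8); the hydroxytyrosol branch is steps 5–7.

**Steps most likely to fail**

Step 2 (the proposed new ring expansion). The lithiated diazo reagent may enolise the hindered lactone instead of adding, and on photolysis carbene O–H insertion or capture by a dithiane sulfur could compete with the Wolff shift. The fallback uses known chemistry, sets out from 6 and comes back at 11, bypassing 9. DIBAL-H at −78 °C reduces the lactone to the lactol tert-butyl 2-[(3R,4R,5S)-4-(1,3-dithian-2-yl)-2-hydroxy-5-methyloxolan-3-yl]acetate F1. Wittig methoxymethylenation (Ph3P=CHOMe) opens it to the hydroxy enol ether tert-butyl (3S)-3-[(1R,2S)-1-(1,3-dithian-2-yl)-2-hydroxypropyl]-5-methoxypent-4-enoate F2. Catalytic TsOH in warm toluene closes the ring and expels methanol to give the enol ether tert-butyl 2-[(2S,3R,4S)-3-(1,3-dithian-2-yl)-2-methyl-3,4-dihydro-2H-pyran-4-yl]acetate F3. Trichloroacetyl chloride/pyridine acylates the enol ether β-carbon to the ketone tert-butyl 2-[(2S,3R,4R)-3-(1,3-dithian-2-yl)-2-methyl-5-(2,2,2-trichloroacetyl)-3,4-dihydro-2H-pyran-4-yl]acetate F4, and haloform cleavage with MeOH/Et3N gives 11.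

Step 1. The basic dithiane anion may add 1,2 or deprotonate the γ-position of the butenolide, which would erode the ee. The fallback sets out from 1 and comes back at 6. A softer vinyl cuprate is added and the enolate trapped with 3, giving the vinyl lactone tert-butyl 2-[(3R,4R,5S)-4-ethenyl-5-methyl-2-oxooxolan-3-yl]acetate F5. Ozonolysis (O3, then Me2S) gives the aldehyde tert-butyl 2-[(3R,4R,5S)-4-formyl-5-methyl-2-oxooxolan-3-yl]acetate F6, and thioacetalisation with propane-1,3-dithiol (cat. I2) gives 6.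

Step 3. Formylation could also occur at the ester CH2, and the tert-butyl ester could suffer in acidic methanol. The fallback sets out from 9 and comes back at 11. Neutral aminomethylenation with tert-butoxybis(dimethylamino)methane, which reacts only at the more acidic lactone CH2, gives the enaminone tert-butyl 2-[(4R,5R,6S)-3-[(dimethylamino)methylidene]-5-(1,3-dithian-2-yl)-6-methyl-2-oxooxan-4-yl]acetate F7. Mild TsOH/MeOH then effects the same acyl-lactone rearrangement with loss of dimethylamine to give 11.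

Further compounds
F1 | step 2 | tert-butyl 2-[(3R,4R,5S)-4-(1,3-dithian-2-yl)-2-hydroxy-5-methyloxolan-3-yl]acetate | OC1O[C@@H](C)[C@H](C2SCCCS2)[C@H]1CC(=O)OC(C)(C)C
F2 | step 2 | tert-butyl (3S)-3-[(1R,2S)-1-(1,3-dithian-2-yl)-2-hydroxypropyl]-5-methoxypent-4-enoate | O[C@@H](C)[C@H](C1SCCCS1)[C@H](C=COC)CC(=O)OC(C)(C)C
F3 | step 2 | tert-butyl 2-[(2S,3R,4S)-3-(1,3-dithian-2-yl)-2-methyl-3,4-dihydro-2H-pyran-4-yl]acetate | C1=CO[C@@H](C)[C@H](C2SCCCS2)[C@H]1CC(=O)OC(C)(C)C
F4 | step 2 | tert-butyl 2-[(2S,3R,4R)-3-(1,3-dithian-2-yl)-2-methyl-5-(2,2,2-trichloroacetyl)-3,4-dihydro-2H-pyran-4-yl]acetate | ClC(Cl)(Cl)C(=O)C1=CO[C@@H](C)[C@H](C2SCCCS2)[C@H]1CC(=O)OC(C)(C)C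
F5 | step 1 | tert-butyl 2-[(3R,4R,5S)-4-ethenyl-5-methyl-2-oxooxolan-3-yl]acetate | O=C1O[C@@H](C)[C@H](C=C)[C@H]1CC(=O)OC(C)(C)C
F6 | step 1 | tert-butyl 2-[(3R,4R,5S)-4-formyl-5-methyl-2-oxooxolan-3-yl]acetate | O=C1O[C@@H](C)[C@H](C=O)[C@H]1CC(=O)OC(C)(C)C
F7 | step 3 | tert-butyl 2-[(4R,5R,6S)-3-[(dimethylamino)methylidene]-5-(1,3-dithian-2-yl)-6-methyl-2-oxooxan-4-yl]acetate | O=C1O[C@@H](C)[C@H](C2SCCCS2)[C@H](C1=CN(C)C)CC(=O)OC(C)(C)C
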